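Its constants were drawn at random within sensible limits; what happens was integrated by code.

Oak holds 0.950 J per D, and the half-life of D by step 2 alone at the charged concentrations, 2.8 min, is shorter than the 5.0 min run, so most of the D looks set to react. The balance of J says otherwise.

in all of them: D 0.40 M; X 0.400 M; time 5.0 min
- oak: J 0.380 M
- cedar: J 0.760 M
- maple: J 1.50 M

    E + Q → E.Q (k1 = 0.014 /M/s)
    D + J → E + Q (k2 = 0.011 /M/s)
    J + X → J.X (k3 = 0.059 /M/s)
    J + E ⇌ J.E, settled at all times (K4 = 7400 /M)

* part of the D that has reacted at the end, oak
* part of the D that has reacted at the end, cedar
* part of the D that has reacted at the end, maple
* what raising the concentration of J from its lowest to its highest value here does to the part of the D that has reacted (changes below 5 percentage points count as none) (it falls / it rises / no change)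

In oak J is charged in the smallest amount, and its half-life by step 3 alone is 0.49 min. The run is ten times that, so I reckon oak from the balance of J, not the clock.

Each reacted D takes one J in step 2. With K4·[J] at 2800 at the start, nearly all of the E takes a second J. X competes for the same free J, which cancels between steps 3 and 2. I call this competition the selectivity factor s, the rate constant of step 3 over that of step 2, 5.36. With y the fraction of D reacted and h the X charged per D charged:

X left, as a fraction of its charge = (1 − y)^s

J spent per D charged = 2y + h[1 − (1 − y)^s]

Setting the spending equal to oak's charge, I solve for y by Newton steps:

y = 12.9 %, then 16.3 %, then 16.5 %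

In cedar one Newton step from 45.0 %, the value with the X charge counted in full, brings the same balance to 46.7 %. In maple the spending at full reaction, 3.00, stays below the charge of 3.75, so the balance sets no ceiling and gives me no number. I expect a rise.

The forecast says 16.5 %, 42.5 % and 86.5 %, and that the part reacted it rises, on the ground that “each D that reacts uses one J directly and a second when the tight binding traps the E as J.E”. Its cedar value lies below mine.

The flask gives 16.5 %, 42.7 % and 86.5 %: it rises, by 70 percentage points.

In oak, D left raised to s gives 37.9 % of the X, and X reads 38 %. The neighbour is like cedar but holds 0.10 M of D, so J stands at 7.60 equiv and h at 4.00. Spending at full reaction is 6.00, below the charge, so J sets no ceiling there. At its reading of 65.1 % reacted, the spending is 5.29, which leaves 30.4 % of the J, and the neighbour reads 30.4 % free J at 5.00 min.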